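**Retrosynthetic overview**

1. Target ⇒ (acetylation, C3 oxidation) a CH2–CH2-linked bis(tertiary alcohol). The 7R carbinol comes from MeLi addition to one ring ketone; the 7S carbinol comes from Wittig methylenation and hydration of the other.
2. The CH2–CH2 bond and the chemical difference between the two rings both come from one step: head-to-head hetero-Diels–Alder dimerisation of a single α-methylene ketone (one molecule as 1-oxadiene, one as dienophile). The spiro-dihydropyran formed is later opened by hydrolysis and SmI2.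
3. Monomer ⇒ trans-fused oxepane by epoxidation and 7-endo cyclisation of a homoprenyl alcohol; its quaternary carbon ⇒ anti cuprate addition to (S)-4-silyloxy-3-methylcyclohexenone with CH2O trapping.
4. Enone ⇒ (S)-carvone (Luche reduction, allylic oxidation, excision of the isopropenyl group).
5. Ring order: cyclohexane (from carvone) → oxepane → dihydropyran (cycloaddition, transient, then opened).

Assumption: the oxepane carbinol carbon C3 (and the transient ketal and epoxide carbons of 5 and 12) are carried as epimer mixtures and left undefined in the SMILES until step 13 removes C3 as a stereocentre. Benzoxepine locants (O1, C2 … C9a) are used for each bicyclic unit; "unit X" is the oxadiene-derived ring, "unit Y" the dienophile-derived ring.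

**Step 1**
Reactants: 1 (S)-(+)-carvone
Product: 2 (1S,5S)-cis-carveol
Conditions: NaBH4, CeCl3·7H2O, MeOH, −78 → 0 °C
Reagents that add atoms: none
Why: Luche 1,2-reduction; hydride adds axially to the half-chair with the isopropenyl group pseudo-equatorial, so the bought C5 centre sets the new carbinol centre cis (the ~5% trans isomer is removed by chromatography at 3).

**Step 2**
Reactants: 2 (1S,5S)-cis-carveol
Product: 3 (1S,5S)-cis-carveol triethylsilyl ether
Conditions: TESCl, imidazole, CH2Cl2, 0 °C → rt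
Reagents that add atoms: chlorotriethylsilane, CC[Si](Cl)(CC)CC
Why: Standard silylation; the silyl ether protects the carbinol and later directs the cuprate to the opposite face.

**Step 3**
Reactants: 3 (1S,5S)-cis-carveol triethylsilyl ether
Product: 4 (4S,6S)-3-methyl-6-(prop-1-en-2-yl)-4-(triethylsilyloxy)cyclohex-2-en-1-one
Conditions: CrO3, 3,5-dimethylpyrazole, CH2Cl2, −20 °C
Reagents that add atoms: chromium trioxide, O=[Cr](=O)=O
Why: Cr(VI)–pyrazole allylic oxidation converts the ring CH2 next to the less substituted alkene carbon into the conjugated enone; the silyloxy centre is untouched and C6 is removed in the next step.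

**Step 4**
Reactants: 4 (4S,6S)-3-methyl-6-(prop-1-en-2-yl)-4-(triethylsilyloxy)cyclohex-2-en-1-one
Product: 6 (S)-3-methyl-4-(triethylsilyloxy)cyclohex-2-en-1-one, via methoxy hydroperoxide 5 (not isolated)
Conditions: O3, MeOH, −78 °C; then FeSO4·7H2O, PhSH, −78 °C → rt
Reagents that add atoms: none
Why: Hydrodealkenylation: ozone cleaves only the electron-rich 1,1-disubstituted alkene, Fe(II) reduces the methoxy hydroperoxide to an alkoxy radical that loses methyl acetate by β-scission, and the α-keto radical takes H from the thiol; the silyloxy centre is not involved.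

**Step 5**
Reactants: 6 (S)-3-methyl-4-(triethylsilyloxy)cyclohex-2-en-1-one; 7 5-bromo-2-methylpent-2-ene
Product: 11 (2R,3S,4S)-4-hydroxy-2-(hydroxymethyl)-3-methyl-3-(4-methylpent-3-en-1-yl)cyclohexan-1-one, via homoprenylmagnesium bromide 8 (not isolated), via magnesium enolate 9 (not isolated), via TES-protected aldol 10 (not isolated)
Conditions: 7, Mg, THF; CuBr·SMe2 (10 mol %), 6, THF, −40 °C; CH2O (g), −78 → −20 °C; then 1 M HCl, THF, rt
Reagents that add atoms: formaldehyde, C=O
Why: Cu-catalysed 1,4-addition occurs anti to the γ-silyloxy group and sets the quaternary carbon, the regiodefined magnesium enolate is hydroxymethylated trans to the new chain (aldol), and the acidic work-up removes the TES group.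

**Step 6**
Reactants: 11 (2R,3S,4S)-4-hydroxy-2-(hydroxymethyl)-3-methyl-3-(4-methylpent-3-en-1-yl)cyclohexan-1-one
Product: 13 (5aS,6R,9aS)-3-hydroxy-6-(hydroxymethyl)-2,2,5a-trimethylperhydro-1-benzoxepin-7-one (trans-fused; C3 epimers), via epoxide 12 (not isolated)
Conditions: mCPBA, NaHCO3, CH2Cl2, 0 °C; then CSA (20 mol %), 0 °C → rt
Reagents that add atoms: 3-chloroperbenzoic acid, OOC(=O)c1cccc(Cl)c1
Why: Prilezhaev epoxidation of the only alkene, then acid-catalysed 7-endo epoxide opening at the tertiary carbon by the ring hydroxyl gives the 2,2-dimethyloxepan-3-ol; the trans ring fusion follows from the existing centres.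

**Step 7**
Reactants: 13 (5aS,6R,9aS)-3-hydroxy-6-(hydroxymethyl)-2,2,5a-trimethylperhydro-1-benzoxepin-7-one (two molecules)
Product: 16 spiro-dihydropyran hetero-Diels–Alder dimer (pyran C5=C6 is the C6=C7 enol ether of unit X; pyran C2 is the spiro C6 of unit Y which keeps its C7 ketone; pyran O axial on unit Y), via primary mesylate 14 (not isolated), via methylene ketone 15 (not isolated)
Conditions: MsCl, Et3N, CH2Cl2, −20 → 0 °C; aqueous wash; then PhMe (2 M), BHT, 90 °C
Reagents that add atoms: none
Why: Selective mesylation of the primary β-hydroxy-ketone OH and E1cB elimination give the α-methylene ketone, which dimerises head-to-head in an inverse-demand hetero-Diels–Alder reaction to forge the CH2–CH2 bond; the spiro centre forms anti to the axial angular methyl and is erased in step 10.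

**Step 8**
Reactants: 16 spiro-dihydropyran hetero-Diels–Alder dimer
Product: 17 hydroxy diketone (unit X: 7-ketone with 6-H; unit Y: 6-hydroxy-7-ketone; units joined C6–CH2–CH2–C6; may sit as its cyclic hemiketal)
Conditions: 1 M HCl, THF–H2O, rt
Reagents that add atoms: water, O
Why: Acid hydrolysis of the cyclic enol ether frees the unit-X ketone, whose α-carbon equilibrates to the equatorial side chain (6S, as in 8-oxolabdanes), and leaves unit Y as a tertiary α-ketol.

**Step 9**
Reactants: 17 hydroxy diketone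
Product: 18 methylene hydroxy ketone (unit X: 7-methylene; unit Y: 6-hydroxy-7-ketone)
Conditions: Ph3PCH3Br, KOtBu, THF, 0 → 50 °C
Reagents that add atoms: methyltriphenylphosphonium bromide, C[P+](c1ccccc1)(c1ccccc1)c1ccccc1.[Br-]
Why: Wittig methylenation is selective for the unit-X ketone because the unit-Y carbonyl is flanked by a fully substituted, deprotonated carbinol carbon next to a quaternary centre.

**Step 10**
Reactants: 18 methylene hydroxy ketone
Product: 19 methylene ketone (unit X: 7-methylene; unit Y: 7-ketone with 6S side chain)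
Conditions: SmI2, THF–MeOH, −78 °C; then K2CO3, MeOH, rt
Reagents that add atoms: none
Why: SmI2 reductive cleavage of the α-hydroxy ketone C–O bond gives the samarium enolate, and protonation with base equilibration sets the equatorial side chain on unit Y.

**Step 11**
Reactants: 19 methylene ketone
Product: 20 methylene triol (unit Y: (7R)-7-hydroxy-7-methyl with axial OH; unit X: 7-methylene)
Conditions: MeLi, THF, −78 → 0 °C
Reagents that add atoms: methyllithium, [Li]C
Why: 1,2-Addition of MeLi from the equatorial face, anti to the syn-axial angular methyl, gives the axial tertiary alcohol (7R).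

**Step 12**
Reactants: 20 methylene triol
Product: 22 tetraol (unit Y: 7R axial OH; unit X: (7S)-7-hydroxy-7-methyl with equatorial OH), via organomercurial 21 (not isolated)
Conditions: Hg(OAc)2, THF–H2O, rt; then NaBH4, aq. NaOH, 0 °C
Reagents that add atoms: water, O
Why: Markovnikov oxymercuration–demercuration; water attacks the tertiary carbon from the open equatorial face (the axial face is blocked by the angular methyl), giving the equatorial alcohol with axial methyl (7S).

**Step 13**
Reactants: 22 tetraol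
Product: 23 diketone diol (both oxepan-3-ones; both tertiary alcohols free)
Conditions: Dess–Martin periodinane, NaHCO3, CH2Cl2, rt
Reagents that add atoms: none
Why: Dess–Martin oxidation converts both secondary carbinols into ketones and merges the C3 epimers; the tertiary alcohols cannot react.

**Step 14**
Reactants: 23 diketone diol
Product: 24 CNP0325605.1, 1-[(5aS,6S,7R,9aS)-7-acetoxy-2,2,5a,7-tetramethyl-3-oxoperhydro-1-benzoxepin-6-yl]-2-[(5aS,6S,7S,9aS)-7-acetoxy-2,2,5a,7-tetramethyl-3-oxoperhydro-1-benzoxepin-6-yl]ethane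
Conditions: Ac2O, Bi(OTf)3 (5 mol %), CH2Cl2, 0 °C → rt
Reagents that add atoms: acetic anhydride, CC(=O)OC(C)=O
Why: Lewis-acid-catalysed acylation esterifies both hindered tertiary alcohols without touching the C–O stereocentres, giving the target.

**Compound list**

1 | (S)-(+)-carvone | CC1=CC[C@@H](CC1=O)C(C)=C | starting material
2 | (1S,5S)-cis-carveol | C1C=C(C)[C@@H](O)C[C@H]1C(C)=C | intermediate
3 | (1S,5S)-cis-carveol triethylsilyl ether | C1C=C(C)[C@@H](O[Si](CC)(CC)CC)C[C@H]1C(C)=C | intermediate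
4 | (4S,6S)-3-methyl-6-(prop-1-en-2-yl)-4-(triethylsilyloxy)cyclohex-2-en-1-one | O=C1C=C(C)[C@@H](O[Si](CC)(CC)CC)C[C@H]1C(C)=C | intermediate
5 | 6-(1-hydroperoxy-1-methoxyethyl) analogue of 4 (methoxy hydroperoxide) | O=C1C=C(C)[C@@H](O[Si](CC)(CC)CC)C[C@H]1C(C)(OC)OO | intermediate (not isolated)
6 | (S)-3-methyl-4-(triethylsilyloxy)cyclohex-2-en-1-one | O=C1C=C(C)[C@@H](O[Si](CC)(CC)CC)CC1 | intermediate
7 | 5-bromo-2-methylpent-2-ene | CC(C)=CCCBr | starting material
8 | (4-methylpent-3-en-1-yl)magnesium bromide | CC(C)=CCC[Mg]Br | intermediate (not isolated)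
9 | bromomagnesium enolate of (3S,4S)-3-methyl-3-(4-methylpent-3-en-1-yl)-4-(triethylsilyloxy)cyclohexanone | Br[Mg]OC1=C[C@](C)(CCC=C(C)C)[C@@H](O[Si](CC)(CC)CC)CC1 | intermediate (not isolated)
10 | (2R,3S,4S)-2-(hydroxymethyl)-3-methyl-3-(4-methylpent-3-en-1-yl)-4-(triethylsilyloxy)cyclohexan-1-one | O=C1CC[C@H](O[Si](CC)(CC)CC)[C@@](C)(CCC=C(C)C)[C@@H]1CO | intermediate (not isolated)
11 | (2R,3S,4S)-4-hydroxy-2-(hydroxymethyl)-3-methyl-3-(4-methylpent-3-en-1-yl)cyclohexan-1-one | O=C1CC[C@H](O)[C@@](C)(CCC=C(C)C)[C@@H]1CO | intermediate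
12 | (2R,3S,4S)-3-[2-(3,3-dimethyloxiran-2-yl)ethyl]-4-hydroxy-2-(hydroxymethyl)-3-methylcyclohexan-1-one | O=C1CC[C@H](O)[C@@](C)(CCC2OC2(C)C)[C@@H]1CO | intermediate (not isolated)
13 | (5aS,6R,9aS)-3-hydroxy-6-(hydroxymethyl)-2,2,5a-trimethylperhydro-1-benzoxepin-7-one | O=C1CC[C@@H]2OC(C)(C)C(O)CC[C@@]2(C)[C@@H]1CO | intermediate
14 | primary methanesulfonate of 13 | O=C1CC[C@@H]2OC(C)(C)C(O)CC[C@@]2(C)[C@@H]1COS(C)(=O)=O | intermediate (not isolated)
15 | (5aS,9aS)-3-hydroxy-2,2,5a-trimethyl-6-methyleneperhydro-1-benzoxepin-7-one | O=C1CC[C@@H]2OC(C)(C)C(O)CC[C@@]2(C)C1=C | intermediate (not isolated)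
16 | spiro-dihydropyran hetero-Diels–Alder dimer of 15 | O=C1CC[C@@H]2OC(C)(C)C(O)CC[C@@]2(C)[C@]13CCC4=C(O3)CC[C@@H]5OC(C)(C)C(O)CC[C@@]45C | intermediate
17 | hydroxy diketone (unit X 7-ketone; unit Y 6-hydroxy-7-ketone) | O=C1CC[C@@H]2OC(C)(C)C(O)CC[C@@]2(C)[C@]1(O)CC[C@@H]3C(=O)CC[C@@H]4OC(C)(C)C(O)CC[C@@]34C | intermediate
18 | methylene hydroxy ketone (unit X 7-methylene; unit Y 6-hydroxy-7-ketone) | O=C1CC[C@@H]2OC(C)(C)C(O)CC[C@@]2(C)[C@]1(O)CC[C@@H]3C(=C)CC[C@@H]4OC(C)(C)C(O)CC[C@@]34C | intermediate
19 | methylene ketone (unit X 7-methylene; unit Y 7-ketone) | O=C1CC[C@@H]2OC(C)(C)C(O)CC[C@@]2(C)[C@@H]1CC[C@@H]3C(=C)CC[C@@H]4OC(C)(C)C(O)CC[C@@]34C | intermediate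
20 | methylene triol (unit Y 7R tertiary alcohol; unit X 7-methylene) | O[C@]1(C)CC[C@@H]2OC(C)(C)C(O)CC[C@@]2(C)[C@@H]1CC[C@@H]3C(=C)CC[C@@H]4OC(C)(C)C(O)CC[C@@]34C | intermediate
21 | acetoxymercuriomethyl carbinol (oxymercuration adduct of 20) | O[C@]1(C)CC[C@@H]2OC(C)(C)C(O)CC[C@@]2(C)[C@@H]1CC[C@@H]3[C@@](C[Hg]OC(C)=O)(O)CC[C@@H]4OC(C)(C)C(O)CC[C@@]34C | intermediate (not isolated)
22 | tetraol (unit Y 7R; unit X 7S tertiary alcohols; two C3 carbinols) | O[C@]1(C)CC[C@@H]2OC(C)(C)C(O)CC[C@@]2(C)[C@@H]1CC[C@@H]3[C@@](C)(O)CC[C@@H]4OC(C)(C)C(O)CC[C@@]34C | intermediate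
23 | diketone diol | O[C@]1(C)CC[C@@H]2OC(C)(C)C(=O)CC[C@@]2(C)[C@@H]1CC[C@@H]3[C@@](C)(O)CC[C@@H]4OC(C)(C)C(=O)CC[C@@]34C | intermediate
24 | CNP0325605.1 (diacetate) | CC(=O)O[C@]1(C)CC[C@@H]2OC(C)(C)C(=O)CC[C@@]2(C)[C@@H]1CC[C@H]1[C@]2(C)CCC(=O)C(C)(C)O[C@H]2CC[C@]1(C)OC(C)=O | target

**Totals**

Total step count: 14. Longest linear sequence: 14 steps (from 1; 7 enters at step 5).

**Steps most likely to fail, with fallbacks**

Step 3. The Cr(VI) oxidation may attack the silyloxy-bearing allylic C–H or the isopropenyl group instead of the ring CH2. The fallback sets out from 2 and returns at 4: acetylate 2 (Ac2O, pyridine) to (1S,5S)-cis-carveyl acetate F1, whose acyloxy group deactivates the carbinol C–H. Oxidise with CrO3/3,5-dimethylpyrazole to the acetoxy enone F2, methanolyse (K2CO3, MeOH, 0 °C) to the hydroxy enone F3, and silylate with TESCl/imidazole to reach 4. This costs two extra steps.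

Step 6. The 6-exo opening to a tetrahydropyran with an exocyclic carbinol can compete with the 7-endo mode. The fallback sets out from 11 and returns at 13: Hg(OCOCF3)2, MeCN, −20 °C, then brine, activates the alkene instead of an epoxide and gives, by Markovnikov 7-endo alkoxymercuration, the organomercurial chloride F4. Oxidative demercuration (NaBH4, O2, DMF) then gives 13.

Step 7. The thermal dimerisation of the hindered methylene ketone may be slow or give oligomers. The fallback sets out from 15 and returns at 19, bypassing 16–18: SmI2/HMPA/t-BuOH reductive β,β′-hydrodimerisation of 15 gives the C2-symmetric diketone F5. One equivalent of Ph3P=CH2, with recycling of recovered material, then gives 19 by statistical mono-olefination, and the route resumes at step 11.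

**Further compounds**

F1 | step 3 | (1S,5S)-cis-carveyl acetate | C1C=C(C)[C@@H](OC(C)=O)C[C@H]1C(C)=C
F2 | step 3 | (4S,6S)-4-acetoxy-3-methyl-6-(prop-1-en-2-yl)cyclohex-2-en-1-one | O=C1C=C(C)[C@@H](OC(C)=O)C[C@H]1C(C)=C
F3 | step 3 | (4S,6S)-4-hydroxy-3-methyl-6-(prop-1-en-2-yl)cyclohex-2-en-1-one | O=C1C=C(C)[C@@H](O)C[C@H]1C(C)=C
F4 | step 6 | (5aS,6R,9aS)-3-(chloromercurio)-6-(hydroxymethyl)-2,2,5a-trimethylperhydro-1-benzoxepin-7-one | O=C1CC[C@@H]2OC(C)(C)C([Hg]Cl)CC[C@@]2(C)[C@@H]1CO
F5 | step 7 | 1,2-bis[(5aS,6S,9aS)-3-hydroxy-2,2,5a-trimethyl-7-oxoperhydro-1-benzoxepin-6-yl]ethane | O=C1CC[C@@H]2OC(C)(C)C(O)CC[C@@]2(C)[C@@H]1CC[C@@H]3C(=O)CC[C@@H]4OC(C)(C)C(O)CC[C@@]34C
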